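Readings and results were computed on assumed constants.

Start with the easy line, the midnight run.

| flask | substrate | partner | remark | time |
|---|---|---|---|---|
| midnight | 1.6 M | 0.40 equiv | run made earlier |  |
| winter | 1.6 M | 1.6 equiv | run made earlier |  |
| flask | 1.6 M | 0.800 equiv |  | 2.5 h |

| run | time / min | substrate / % | single product / % |
|---|---|---|---|
| midnight | 30.0 | 68 | 11 |
| midnight | 60.0 | 66 | 10 |
| midnight | 90.0 | 69 | 11 |
| midnight | 120 | 69 | 6 |
| winter | 15.0 | 16 | 10 |
| winter | 40.0 | 12 | 8 |
| winter | 80.0 | 9 | 8 |
| winter | 120 | 7 | 7 |

(standard deviation of a reading: 1.5 percentage points)

- amount of substrate at 2.5 h, in percent of the substrate charged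
- amount of single product at 2.5 h, in percent of the substrate charged
- amount of other mono adduct at 2.5 h, in percent of the substrate charged
- amount of bis adduct at 2.5 h, in percent of the substrate charged

- what was read earlier has a scatter of 1.5 percentage points, one standard deviation

Its substrate reads 68% at 30.0 min and 69% at 120 min, flat within the scatter, so you may replace that curve by its mean, 68.0%. Call this the survival per portion, the fraction of substrate still there after a portion of 0.40 equiv of partner has acted at [substrate] = 1.6 M.

The new flask charges twice that partner. So if the second portion acts like the first, the flask's substrate falls to the survival squared, 46.2%, and the error of the mean moves this by about 1 percentage point. But the winter run warns you: the same rule gives 21.4% for its 1.6 equiv, while its last reading is 7%, so there the rule reads high. You therefore commit to 46.2% or a little under.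

The forecast gives 43% substrate, 13% single product, 21% other mono adduct and 23% bis adduct, and it says of this flask: “the partner should be exhausted well before 2.5 h”. Its substrate lies 3.2 points under your reckoning.

The flask gives 44.2% substrate, 10.6% single product, 1.94% other mono adduct and 24.2% bis adduct.

    substrate + partner → single product + released group (k = 0.130 M⁻¹ min⁻¹)
    substrate + partner → other mono adduct + released group (k = 0.00480 M⁻¹ min⁻¹)
    partner + single product → bis adduct + released group (k = 0.230 M⁻¹ min⁻¹)
    partner + other mono adduct → bis adduct + released group (k = 0.00720 M⁻¹ min⁻¹)
    single product ⇌ isomer of the product (K = 1.80, k = 0.0370 min⁻¹)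

So the forecast and the flask part on other mono adduct, and the step to it turned over 1.99% of the substrate charged. With partner, the limiting reagent, at 0% after 2.50 h, the survival squared stood 2.0 points above this flask's substrate. Taken to the neighbour flask with 0.480 equiv of partner, it gives 63.0%, and that flask holds 62.6% substrate after 2.50 h.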